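the same everywhere: protic impurity 14.4 mM; initiator 0.96 mM

|  | free monomer | remark | time |
|---|---|---|---|
| gamma | 24 mM | run made earlier |  |
| flask | 48 mM |  | 10 d |

gamma run (percent of the free monomer charged)

| time / d | monomer in chains / % | free monomer / % |
|---|---|---|
| 0.250 | 4 | 40 |
| 0.417 | 6 | 37 |
| 0.625 | 7 | 30 |
| 1.04 | 6 | 29 |
| 1.67 | 12 | 26 |
| 3.00 | 20 | 23 |

(readings scatter by 1.5 percentage points)

- average number of monomer units in a chain (living and dead chains, two that joined counted as one) at 10 d
- part of the free monomer that has reacted at 10 d

- the average divides the monomer in chains by the number of chains, living and dead together; two radicals that join make one chain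
- candidate steps: initiator -> 2 initiating radical; free monomer + initiating radical -> growing radical + monomer in chains; free monomer + growing radical -> monomer in chains + growing radical; 2 growing radical -> dead chain; protic impurity + free monomer -> quenched substrate
- the earlier runs do not show the number of chains; that part of a forecast is a guess

I decided to carry one number from the gamma run into the flask: the growth exposure, which is the mean pseudo-first-order rate of growth times the time it acts, or the natural logarithm of the free monomer after the quench over the free monomer at the end.

The fastest rung was the quench. A one-for-one loss to the protic impurity leaves 40.0% of the gamma charge for free monomer and monomer in chains together, and the sum of those two readings averaged 40.0%. The first reading, at 0.250 d, already held 4% in chains, so growth ran beside the quench, and I started my reckoning from the balance value, not from that reading.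

On the next rung I replaced the curve by its mean rate from 1.04 d to 3.00 d, which read 0.118 d⁻¹, with the scatter of those readings in it. From the balance value to the last reading the gamma run gave 0.553, the growth exposure, uncertain by about 0.0652 from the scatter.

The slowest rung was the asked time. I could not read from these scattered points how growth fades over the 7.00 d after the last reading, so I took two ends: growth stopping there leaves the exposure as it stood, and growth held at the mean rate raises it to 1.38.

The flask has the same initiator charge, so I assumed the same exposure. That was an assumption, since starting chains takes monomer too, up to 8.00% of the gamma charge against 4.00% of the flask's. In the flask the quench leaves 70.0%, which gives between 40.3% and 17.6% free monomer left, so c between 59.7% and 82.4%. Guessing one chain per initiator charged, I got dp between 14.9 and 26.2.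

The forecast stood above both my upper ends: it gave c 87% (78% to 93%), on the ground of “no clear slowing”, and dp 60 (30 to 200). The flask gave dp 16.3 and c 62.5%.

    initiator → 2 initiating radical (k = 0.0250 h⁻¹)
    free monomer + initiating radical → growing radical + monomer in chains (k = 77000 M⁻¹ s⁻¹)
    free monomer + growing radical → monomer in chains + growing radical, rate k3*[growing radical]*[free monomer] (k = 2.20 × 10⁶ M⁻¹ h⁻¹)
    2 growing radical → dead chain (k = 6.20 × 10⁸ M⁻¹ s⁻¹)
    protic impurity + free monomer → quenched substrate (k = 28.0 M⁻¹ h⁻¹)

The half-life of the initiator, 1.2 d, is shorter than the 4.0 d half-life of free monomer by growth at 0.0236 d. At 10.0 d the flask held 0.25% of its initiator beside 38% of its free monomer, and that growth half-life had become 80 d. In a neighbour flask with 24 mM of protic impurity, the same two ends of the exposure leave between 28.8% and 12.6% free monomer, so c between 71.2% and 87.4%. The computed neighbour kept 26%, with c of 74.1%.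

(Readings and results were computed on assumed constants, and the scatter is random.)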